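**Retrosynthetic overview**

- The two cinnamoyl esters (caffeate on O3, p-coumarate on O4) and the C7–O5 lactone of 1,5-quinide are disconnected last. In the lactone chair O3 is equatorial and O4 axial, so they are acylated in that order.
- O3 comes from O4 by iodocarbonate cyclisation across C2=C3 of a cyclohex-2-ene-1,4-diol, which comes from O–O reduction of a 2,3-dioxabicyclo[2.2.2]oct-7-ene.
- Feature carrying the strategy: in the cyclohexane ring, O1 (on C1, which bears the carboxyl carbon C7) and O4 (on C4) are cis and 1,4-related, and both are trans to O5 (on C5). One O2 molecule can therefore deliver both across C1 and C4 of a cyclohexa-1,3-diene, on the face opposite the C5 silyloxy group.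
- The diene comes from furan and an acryloyl imide: enantioselective Diels–Alder (sets C5), methanolysis, base-induced opening of the oxygen bridge, silylation.
- Ring order: oxanorbornene (step 1), carbocyclic diene (step 3), peroxide bridge (step 5), cyclic carbonate (step 8), lactone (step 11).

Key step: step 5

Assumption: ring atoms carry quinic acid numbering (O3 cis to O4, O5 trans), and the (R,R) ligand in step 1 is taken to give the (1R,2R,4R) adduct; if the sense of induction is the reverse, the (S,S) ligand is used and nothing else changes.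

**Route**

Step 1
Reactants: 1 furan; 2 3-acryloyl-1,3-oxazolidin-2-one
Product: 3 3-{[(1R,2R,4R)-7-oxabicyclo[2.2.1]hept-5-en-2-yl]carbonyl}-1,3-oxazolidin-2-one (endo adduct)
Conditions: [Cu((R,R)-t-Bu-box)](SbF6)2 (5 mol %; divalent copper; ligand = 2,2'-(propane-2,2-diyl)bis[(4R)-4-tert-butyl-4,5-dihydro-1,3-oxazole]), furan (10 equiv), CH2Cl2, −78 °C; recrystallisation
Reagents that add atoms: none
Why: Bidentate binding of the imide to the cationic copper bis(oxazoline) complex activates the dienophile and shields one face, so the endo Diels–Alder adduct should form enantioselectively at a temperature where cycloreversion is frozen; the bridgehead C4 set here becomes C5 of the target, and recrystallisation removes the exo isomer, which carries the opposite bridgehead configuration.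

Step 2
Reactants: 3 imide adduct
Product: 4 methyl (1R,2R,4R)-7-oxabicyclo[2.2.1]hept-5-ene-2-carboxylate
Conditions: NaOMe (1.1 equiv), MeOH/CH2Cl2, −20 → 0 °C; AcOH quench
Reagents that add atoms: sodium methoxide, [Na+].[O-]C
Why: Imide methanolysis at the exocyclic carbonyl releases the oxazolidinone without touching the bridgehead centres, and any epimerisation at C2 is harmless because C2 becomes sp2 in step 3.

Step 3
Reactants: 4 methyl oxanorbornene ester
Product: 5 methyl (5R)-5-hydroxycyclohexa-1,3-diene-1-carboxylate
Conditions: LiN(SiMe3)2 (1.15 equiv), THF, −78 → 0 °C; AcOH quench at −78 °C; used at once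
Reagents that add atoms: none
Why: The ester enolate formed at C2 expels the bridging oxygen from C1 in an E1cB β-elimination driven by strain release, giving the conjugated dienoate while the carbinol carbon (former C4, now C5) keeps its configuration.

Step 4
Reactants: 5 dienol; 6 tert-butyldimethylsilyl chloride
Product: 7 methyl (5R)-5-[(tert-butyldimethylsilyl)oxy]cyclohexa-1,3-diene-1-carboxylate
Conditions: imidazole, DMF, 0 °C → rt
Reagents that add atoms: none
Why: Imidazole-promoted silylation of the secondary allylic alcohol is routine, and the bulky ether both suppresses dehydration to methyl benzoate and provides the facial control element for step 5.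

Step 5
Reactants: 7 silyloxy dienoate; 8 dioxygen (converted in the flask to singlet oxygen)
Product: 9 methyl (1R,4R,5R)-5-[(tert-butyldimethylsilyl)oxy]-2,3-dioxabicyclo[2.2.2]oct-7-ene-1-carboxylate
Conditions: O2 (1 atm, bubbling), 5,10,15,20-tetraphenylporphyrin (1 mol %), visible light (white LED), CH2Cl2, −30 °C; concentrated cold and used at once
Reagents that add atoms: none
Why: Energy transfer from photoexcited tetraphenylporphyrin gives singlet oxygen, which adds to the cisoid diene C1=C2–C3=C4 of 7 in a concerted suprafacial [4+2] cycloaddition that forms C1–O and C4–O and leaves the alkene at C2=C3. The closest known reaction is the photooxygenation of cyclohexa-1,3-dienes to 2,3-dioxabicyclo[2.2.2]octenes (the α-terpinene to ascaridole type), here on a diene made less electron-rich by the C1 ester and therefore expected to react more slowly but in the same way. The six-membered 1,2-dioxine ring (C1–O–O–C4–C3=C2) is closed by cycloaddition, both bonds in one event, so no exo or endo cyclisation mode is involved and the two-oxygen bridge is necessarily cis across C1 and C4. The new stereocentres, quaternary C1 and C4, are both fixed by the face of approach, which the C5 stereocentre controls: the silyloxy group on C5, next to the diene terminus C4, shields the face it occupies, so O2 should enter anti and place O1 and O4 trans to O5 as in quinic acid. The step needs facial selectivity (from the C5 silyl ether) and periselectivity for [4+2] over ene hydroperoxidation and [2+2] addition (from the ring-locked cisoid diene, the aprotic solvent and the low temperature); base and heat are avoided so that the peroxide neither undergoes Kornblum–DeLaMare opening nor loses silanol.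

Step 6
Reactants: 9 endoperoxide
Product: 10 methyl (1R,4R,5R)-5-[(tert-butyldimethylsilyl)oxy]-1,4-dihydroxycyclohex-2-ene-1-carboxylate (O1 and O4 cis, both trans to O5)
Conditions: thiourea (1.5 equiv), MeOH/CH2Cl2, 0 °C → rt
Reagents that add atoms: none
Why: Thiourea reduces the O–O bond by attack of sulfur on oxygen without breaking a C–O bond, so the cis-1,4-diol keeps the configuration set in step 5 and the alkene, ester and silyl ether are untouched.

Step 7
Reactants: 10 ene-diol
Product: 11 methyl (1R,4R,5R)-4-[(tert-butoxycarbonyl)oxy]-5-[(tert-butyldimethylsilyl)oxy]-1-hydroxycyclohex-2-ene-1-carboxylate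
Conditions: Boc2O (1.2 equiv), DMAP (0.1 equiv), MeCN, 0 °C → rt
Reagents that add atoms: di-tert-butyl dicarbonate, CC(C)(C)OC(=O)OC(=O)OC(C)(C)C
Why: DMAP-catalysed carbonate formation should select the secondary allylic C4 hydroxyl over the tertiary C1 hydroxyl, which is hindered and deactivated by the geminal ester.

Step 8
Reactants: 11 allylic tert-butyl carbonate
Product: 12 methyl 5-O-(tert-butyldimethylsilyl)-3,4-O-carbonyl-2-iodoquinate (iodine on C2 trans to O3 and cis to the ester; cyclohexane numbering 1S,2R,3S,4R,5R)
Conditions: IBr (1.5 equiv), toluene/CH2Cl2, −78 °C; aq. Na2S2O3/NaHCO3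
Reagents that add atoms: iodine monobromide, IBr
Why: In this iodocarbonate cyclisation the carbonyl oxygen of the C4 carbonate opens the reversibly formed iodonium ion at C3 from its own face (trans-diaxial, five-membered cis-fused carbonate) and bromide removes the tert-butyl group, so O3 is set cis to O4 and iodine lands on C2.

Step 9
Reactants: 12 iodocarbonate
Product: 13 methyl 5-O-(tert-butyldimethylsilyl)-3,4-O-carbonylquinate (cyclohexane numbering 1S,3R,4R,5R)
Conditions: Bu3SnH (1.5 equiv), AIBN (0.1 equiv), toluene, 80 °C
Reagents that add atoms: none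
Why: Radical chain deiodination replaces the C2 iodine by hydrogen without touching a stereocentre, since a β-carbonate oxygen does not fragment at a rate that competes with hydrogen transfer from the tin hydride.

Step 10
Reactants: 13 protected quinate
Product: 15 (−)-quinic acid [(1S,3R,4S,5R)-1,3,4,5-tetrahydroxycyclohexane-1-carboxylic acid], via lithium 5-O-(tert-butyldimethylsilyl)quinate 14 (not isolated)
Conditions: LiOH (5 equiv), THF/MeOH/H2O, 0 °C → rt; then 2 M HCl to pH 1, rt; ion-exchange resin (H+ form)
Reagents that add atoms: lithium hydroxide, [Li+].[OH-]; water, O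
Why: Saponification cleaves the cyclic carbonate and the methyl ester, and the following aqueous acid removes the secondary silyl ether, all at oxygen–carbonyl or oxygen–silicon bonds so that no ring stereocentre is affected.

Step 11
Reactants: 15 quinic acid
Product: 16 1,5-quinide [(1S,3R,4R,5R)-1,3,4-trihydroxy-6-oxabicyclo[3.2.1]octan-7-one]
Conditions: p-TsOH·H2O (5 mol %), toluene/DMF, reflux, Dean–Stark
Reagents that add atoms: none
Why: Acid-catalysed lactonisation with removal of water joins C7 to O5, the only hydroxyl cis to the carboxyl group, which masks both and leaves O3 equatorial and O4 axial.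

Step 12
Reactants: 17 caffeic acid
Product: 18 3,4-di-O-acetylcaffeic acid [(E)-3-(3,4-diacetoxyphenyl)prop-2-enoic acid]
Conditions: Ac2O, pyridine, rt; dilute aq. HCl work-up
Reagents that add atoms: acetic anhydride, CC(=O)OC(C)=O
Why: Phenol acetylation is routine and the aqueous work-up hydrolyses any mixed anhydride back to the free acid.

Step 13
Reactants: 16 1,5-quinide; 18 3,4-di-O-acetylcaffeic acid
Product: 20 3-O-(3,4-di-O-acetylcaffeoyl)-1,5-quinide, via 3,4-di-O-acetylcaffeoyl chloride 19 (not isolated)
Conditions: 18 (1.05 equiv), (COCl)2, DMF (cat.), CH2Cl2, 0 °C → rt, evaporate; then 16, pyridine, CH2Cl2/THF, −20 → 0 °C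
Reagents that add atoms: none
Why: With one equivalent of acid chloride at low temperature, acylation should take the equatorial secondary O3 in preference to the axial O4 and the tertiary bridgehead O1, as in other selective functionalisations of the equatorial hydroxyl of this lactone.

Step 14
Reactants: 21 p-coumaric acid
Product: 22 4-O-acetyl-p-coumaric acid [(E)-3-(4-acetoxyphenyl)prop-2-enoic acid]
Conditions: Ac2O, pyridine, rt; dilute aq. HCl work-up
Reagents that add atoms: acetic anhydride, CC(=O)OC(C)=O
Why: Routine phenol acetylation, as in step 12.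

Step 15
Reactants: 20 3-O-acyl quinide; 22 4-O-acetyl-p-coumaric acid
Product: 24 3-O-(3,4-di-O-acetylcaffeoyl)-4-O-(4-O-acetyl-p-coumaroyl)-1,5-quinide, via 4-O-acetyl-p-coumaroyl chloride 23 (not isolated)
Conditions: 22 (1.3 equiv), (COCl)2, DMF (cat.), CH2Cl2, 0 °C → rt, evaporate; then 20, pyridine, DMAP (0.1 equiv), CH2Cl2, 0 °C → rt
Reagents that add atoms: none
Why: DMAP-catalysed acylation of the remaining secondary (axial) O4 should outpace acylation of the tertiary α-hydroxy lactone O1, which needs more forcing conditions.

Step 16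
Reactants: 24 protected diester lactone
Product: 25 3-O-(E)-caffeoyl-4-O-(E)-p-coumaroylquinic acid (1R,3R,4S,5R; the target)
Conditions: 2 M aq. HCl/THF, rt, several days, protected from light
Reagents that add atoms: water, O
Why: Aqueous acid hydrolyses the three aryl acetates and the strained bicyclic lactone much faster than the two alkyl cinnamates, and acidic conditions keep acyl migration between neighbouring oxygens slow.

**Compound list**

1 | furan | c1ccoc1 | starting material
2 | 3-acryloyl-1,3-oxazolidin-2-one | C=CC(=O)N1CCOC1=O | starting material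
3 | 3-{[(1R,2R,4R)-7-oxabicyclo[2.2.1]hept-5-en-2-yl]carbonyl}-1,3-oxazolidin-2-one | O=C1OCCN1C(=O)[C@@H]2C[C@@H]3C=C[C@H]2O3 | intermediate
4 | methyl (1R,2R,4R)-7-oxabicyclo[2.2.1]hept-5-ene-2-carboxylate | COC(=O)[C@@H]1C[C@@H]2C=C[C@H]1O2 | intermediate
5 | methyl (5R)-5-hydroxycyclohexa-1,3-diene-1-carboxylate | COC(=O)C1=CC=C[C@H](O)C1 | intermediate
6 | tert-butyldimethylsilyl chloride | C[Si](C)(Cl)C(C)(C)C | starting material
7 | methyl (5R)-5-[(tert-butyldimethylsilyl)oxy]cyclohexa-1,3-diene-1-carboxylate | COC(=O)C1=CC=C[C@H](O[Si](C)(C)C(C)(C)C)C1 | intermediate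
8 | dioxygen (as singlet oxygen) | O=O | starting material
9 | methyl (1R,4R,5R)-5-[(tert-butyldimethylsilyl)oxy]-2,3-dioxabicyclo[2.2.2]oct-7-ene-1-carboxylate | COC(=O)[C@@]12C=C[C@@H](OO1)[C@H](O[Si](C)(C)C(C)(C)C)C2 | intermediate
10 | methyl (1R,4R,5R)-5-[(tert-butyldimethylsilyl)oxy]-1,4-dihydroxycyclohex-2-ene-1-carboxylate | COC(=O)[C@]1(O)C=C[C@@H](O)[C@H](O[Si](C)(C)C(C)(C)C)C1 | intermediate
11 | methyl (1R,4R,5R)-4-[(tert-butoxycarbonyl)oxy]-5-[(tert-butyldimethylsilyl)oxy]-1-hydroxycyclohex-2-ene-1-carboxylate | COC(=O)[C@]1(O)C=C[C@@H](OC(=O)OC(C)(C)C)[C@H](O[Si](C)(C)C(C)(C)C)C1 | intermediate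
12 | methyl 5-O-(tert-butyldimethylsilyl)-3,4-O-carbonyl-2-iodoquinate (I trans to O3) | COC(=O)[C@]1(O)[C@H](I)[C@H]2OC(=O)O[C@H]2[C@H](O[Si](C)(C)C(C)(C)C)C1 | intermediate
13 | methyl 5-O-(tert-butyldimethylsilyl)-3,4-O-carbonylquinate | COC(=O)[C@]1(O)C[C@H]2OC(=O)O[C@H]2[C@H](O[Si](C)(C)C(C)(C)C)C1 | intermediate
14 | lithium 5-O-(tert-butyldimethylsilyl)quinate | [Li+].[O-]C(=O)[C@]1(O)C[C@@H](O)[C@@H](O)[C@H](O[Si](C)(C)C(C)(C)C)C1 | intermediate (not isolated)
15 | (−)-quinic acid | OC(=O)[C@]1(O)C[C@@H](O)[C@@H](O)[C@H](O)C1 | intermediate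
16 | 1,5-quinide | O=C1O[C@@H]2C[C@@]1(O)C[C@@H](O)[C@H]2O | intermediate
17 | caffeic acid | OC(=O)/C=C/c1ccc(O)c(O)c1 | starting material
18 | 3,4-di-O-acetylcaffeic acid | OC(=O)/C=C/c1ccc(OC(C)=O)c(OC(C)=O)c1 | intermediate
19 | 3,4-di-O-acetylcaffeoyl chloride | ClC(=O)/C=C/c1ccc(OC(C)=O)c(OC(C)=O)c1 | intermediate (not isolated)
20 | 3-O-(3,4-di-O-acetylcaffeoyl)-1,5-quinide | O=C1O[C@@H]2C[C@@]1(O)C[C@@H](OC(=O)/C=C/c3ccc(OC(C)=O)c(OC(C)=O)c3)[C@H]2O | intermediate
21 | p-coumaric acid | OC(=O)/C=C/c1ccc(O)cc1 | starting material
22 | 4-O-acetyl-p-coumaric acid | OC(=O)/C=C/c1ccc(OC(C)=O)cc1 | intermediate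
23 | 4-O-acetyl-p-coumaroyl chloride | ClC(=O)/C=C/c1ccc(OC(C)=O)cc1 | intermediate (not isolated)
24 | 3-O-(3,4-di-O-acetylcaffeoyl)-4-O-(4-O-acetyl-p-coumaroyl)-1,5-quinide | O=C1O[C@@H]2C[C@@]1(O)C[C@@H](OC(=O)/C=C/c3ccc(OC(C)=O)c(OC(C)=O)c3)[C@H]2OC(=O)/C=C/c4ccc(OC(C)=O)cc4 | intermediate
25 | 3-O-caffeoyl-4-O-p-coumaroylquinic acid (1R,3R,4S,5R) | O=C(/C=C/c1ccc(O)cc1)O[C@H]1[C@H](O)C[C@](O)(C(=O)O)C[C@H]1OC(=O)/C=C/c1ccc(O)c(O)c1 | target

**Step count**

Total: 16 steps. Longest linear sequence: 14 steps (steps 1–11, 13, 15, 16); steps 12 and 14 are one-step side branches.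

**Steps most likely to fail**

1. Step 5 (key photooxygenation). The ester-bearing diene may react slowly with electrophilic singlet oxygen, so that sensitiser bleaching, ene-type hydroperoxidation at the allylic C–H bonds and loss of silanol with aromatisation overtake the cycloaddition. Fallback, setting out from 7 and returning at 9: the ester is reduced with i-Bu2AlH (CH2Cl2, −78 °C) to the electron-richer diene [(5R)-5-(tert-butyldimethylsilyloxy)cyclohexa-1,3-dien-1-yl]methanol F1. This is photooxygenated under the conditions of step 5, with the same anti control by the C5 silyl ether, to give [(1R,4R,5R)-5-(tert-butyldimethylsilyloxy)-2,3-dioxabicyclo[2.2.2]oct-7-en-1-yl]methanol F2. Oxidation of the primary alcohol with TEMPO (cat.)/PhI(OAc)2 in MeCN/water gives (1R,4R,5R)-5-(tert-butyldimethylsilyloxy)-2,3-dioxabicyclo[2.2.2]oct-7-ene-1-carboxylic acid F3, and Me3SiCHN2 in toluene/MeOH returns methyl ester 9.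

2. Step 8 (iodocarbonate cyclisation). The iodonium ion may be captured by the free tertiary hydroxyl or the ester carbonyl instead of the carbonate, iodonium formation on the more hindered face may be slow, or acid released by tert-butyl cation elimination may strip the silyl ether. Fallback, setting out from diol 10 (step 7 is left out) and returning at 15: mCPBA (NaHCO3, CH2Cl2, 0 °C), directed by the two allylic hydroxyls on the same face, gives methyl 5-(tert-butyldimethylsilyloxy)-2,3-epoxy-1,4-dihydroxycyclohexane-1-carboxylate with the epoxide cis to O1 and O4 F4. LiI/AcOH in THF opens it trans-diaxially at C2, the only mode that keeps the ester, O4 and the silyloxy group equatorial, to give methyl 5-O-(tert-butyldimethylsilyl)-2-iodoquinate F5. Bu3SnH/AIBN then gives methyl 5-O-(tert-butyldimethylsilyl)quinate F6, which under the conditions of step 10 passes through lithium salt 14 to quinic acid 15.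

3. Step 13 (first acylation of the quinide). Acylation may spread over O3, O4 and the tertiary O1, or the first-formed ester may migrate between the cis-related O3 and O4 under the basic conditions. Fallback, setting out from 16 and returning at 20: Bu2SnO (toluene, reflux, water removed) converts the cis-diol into 3,4-O-dibutylstannylene-1,5-quinide F7, in which tin activates only O3 and O4 and passes the acyl group to the equatorial oxygen. Addition of acid chloride 19 at 0 °C without amine base, then aqueous work-up, should give 20, which rejoins the route before step 15.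

**Further compounds**

F1 | step 5 | [(5R)-5-(tert-butyldimethylsilyloxy)cyclohexa-1,3-dien-1-yl]methanol | OCC1=CC=C[C@H](O[Si](C)(C)C(C)(C)C)C1
F2 | step 5 | [(1R,4R,5R)-5-(tert-butyldimethylsilyloxy)-2,3-dioxabicyclo[2.2.2]oct-7-en-1-yl]methanol | OC[C@@]12C=C[C@@H](OO1)[C@H](O[Si](C)(C)C(C)(C)C)C2
F3 | step 5 | (1R,4R,5R)-5-(tert-butyldimethylsilyloxy)-2,3-dioxabicyclo[2.2.2]oct-7-ene-1-carboxylic acid | OC(=O)[C@@]12C=C[C@@H](OO1)[C@H](O[Si](C)(C)C(C)(C)C)C2
F4 | step 8 | methyl 5-(tert-butyldimethylsilyloxy)-2,3-epoxy-1,4-dihydroxycyclohexane-1-carboxylate (epoxide cis to O1 and O4) | COC(=O)[C@]1(O)[C@H]2O[C@H]2[C@@H](O)[C@H](O[Si](C)(C)C(C)(C)C)C1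
F5 | step 8 | methyl 5-O-(tert-butyldimethylsilyl)-2-iodoquinate (I trans to O3) | COC(=O)[C@]1(O)[C@H](I)[C@@H](O)[C@@H](O)[C@H](O[Si](C)(C)C(C)(C)C)C1
F6 | step 8 | methyl 5-O-(tert-butyldimethylsilyl)quinate | COC(=O)[C@]1(O)C[C@@H](O)[C@@H](O)[C@H](O[Si](C)(C)C(C)(C)C)C1
F7 | step 13 | 3,4-O-dibutylstannylene-1,5-quinide | O=C1O[C@@H]2C[C@@]1(O)C[C@H]3O[Sn](CCCC)(CCCC)O[C@@H]23
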